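The runs stem from a simulated flask for substances that don't exist, and the scatter is random.

A fitted curve tempts one to trust a ratio further than its smaller partner allows: ochre's first ratio, 21.7 at 1.00 h, rests on isomer of 0.9% read with a scatter of 0.5 percentage points, so for the early questions I gave no number of my own and said that target stood far ahead; the forecast below differs from me here and gives numbers. In these flasks substrate takes up reagent, fed from the gas, to give target and its isomer, and reagent also turns target into over-reaction product.

| flask | substrate | gas | remark | time |
|---|---|---|---|---|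
| ochre | 0.12 M | 23 mM (held) | run made earlier |  |
| blue | 0.19 M | 23 mM (held) | run made earlier |  |
| flask | 0.25 M | 23 mM (held) |  | 20 h |

| run | time / h | target / % | isomer of the product / % |
|---|---|---|---|
| ochre | 1.00 | 19.5 | 0.9 |
| ochre | 3.00 | 29.1 | 1.4 |
| ochre | 6.00 | 24.4 | 3.2 |
| ochre | 8.00 | 21.1 | 3.8 |
| ochre | 12.0 | 16.1 | 5.9 |
| ochre | 15.0 | 13.2 | 7.0 |
| blue | 1.33 | 20.8 | 0.8 |
| blue | 2.00 | 25.7 | 1.5 |
| blue | 4.00 | 27.3 | 3.0 |
| blue | 6.00 | 24.9 | 3.8 |
| blue | 10.0 | 19.5 | 5.0 |
| blue | 15.0 | 13.5 | 6.3 |

(scatter of a reading: 0.5 percentage points)

1. ratio of target to isomer of the product at 12 min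
2. ratio of target to isomer of the product at 2.0 h
3. ratio of target to isomer of the product at 20 h
4. which of target and isomer of the product there is more of at 20 h

- at the start none of reagent is dissolved
- reactions considered so far: substrate + reagent <-> target; substrate + reagent <-> isomer of the product; gas <-> reagent; reagent + target -> over-reaction product

What I could count was fade. Blue's target fell from 27.3% of the charge at 4.00 h to 13.5% at 15.0 h. That gave 10.8 h, my fade half-life: the time in which the amount of target halves after its highest reading, a pseudo-first-order reading. Ochre gave 10.5 h, so I carried blue's value and peak to the flask.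

Two extremes bracketed 20 h. Counting no half-lives left target at 27.3%; counting from the start, 1.85 half-lives, left 7.59%. I placed the flask between them, since blue's target rose up to its highest reading before it faded, so I counted from 4.00 h: 1.48 half-lives, leaving 9.80%. Continuing blue's last isomer gain gave 7.60%, so my ratio was 1.29, with the lower extreme a tie.

The forecast gave 22, 18 and 1.3, with target ahead: “Target stays narrowly ahead.”

The flask gave 39.3, 20.9 and 1.34, with 10.1% target against 7.56% isomer.

    substrate + reagent ⇌ target (K = 29.0 L mol⁻¹, k = 0.00554 L mol⁻¹ s⁻¹)
    substrate + reagent ⇌ isomer of the product (K = 198 L mol⁻¹, k = 1.33 × 10⁻⁴ L mol⁻¹ s⁻¹)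
    gas ⇌ reagent, rate k3*(csat - [reagent]) (kL = 0.00163 s⁻¹)
    reagent + target → over-reaction product (k = 0.00245 L mol⁻¹ s⁻¹)

Target's half-life for going back to substrate and reagent is 1.0 h, shorter than my fade half-life of 10.8 h and than 20 h. The fade half-life therefore describes the amount of target, not the life of one molecule of it.

For the neighbour with 0.62 M of substrate, the same half-life and peak give 9.80% target again. The computed neighbour holds 12.8% target and 7.40% isomer, a ratio of 1.73.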